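The pyran ring of the chromene is opened at C4a–C4. Ring oxygen O1 sits on C8a, next to the acyl-bearing C8, so an aryl ether on that oxygen has one free ortho carbon only, the future C4a, and the C3=C4 alkene can be read as a former alkyne. A gold(I)-catalysed 6-endo-dig hydroarylation of a 1,1-dimethylpropargyl aryl ether therefore closes the pyran ring and forms C4a–C4 regiospecifically in one operation. Its precursor is the bis-MOM ether of (S)-2-methylbutanoylphloroglucinol carrying the propargyl ether on the oxygen ortho to the ketone. MOM removal and a Mannich-type methylene bridge from C6 to the pyrone finish the target.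

Key step: step 4

Remark (assumption): the ketone α-carbon is (S) in the target and in every intermediate. The descriptor does not change from acid 1 onwards, because the carbonyl-bearing substituent outranks ethyl and methyl throughout. The pyrone is written as its 4-hydroxy-2-pyranone tautomer.

Step 1
Reactants: 1 (S)-2-methylbutanoic acid; 2 phloroglucinol
Product: 4 (S)-2-methyl-1-(2,4,6-trihydroxyphenyl)butan-1-one, via (S)-2-methylbutanoyl chloride 3 (not isolated)
Conditions: (COCl)2 (1.0 equiv), cat. DMF, CH2Cl2, 0 °C → rt; then 2, AlCl3 (3–4 equiv), PhNO2/CH2Cl2, 0 °C → rt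
Reagents that add atoms: none
Why: Friedel–Crafts acylation, in which the acid chloride made in the flask acylates one of the three equivalent ring carbons of phloroglucinol under AlCl3 and the new ketone deactivates the ring against a second acylation, while the α-stereocentre of 1 is carried through because no base is present and the temperature stays at or below room temperature (ee to be checked by chiral HPLC).

Step 2
Reactants: 4 (S)-2-methyl-1-(2,4,6-trihydroxyphenyl)butan-1-one
Product: 5 (S)-1-[2-hydroxy-4,6-bis(methoxymethoxy)phenyl]-2-methylbutan-1-one
Conditions: MOMCl (2.2 equiv), i-Pr2NEt (2.5 equiv), CH2Cl2, 0 °C → rt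
Reagents that add atoms: chloromethyl methyl ether, COCCl
Why: Base-mediated O-alkylation (Williamson-type acetal formation), in which the two ortho hydroxyls of 4 are equivalent and the one hydrogen-bonded to the ketone carbonyl is the least nucleophilic, so two equivalents of MOMCl should cap the para and one ortho oxygen and leave the chelated phenol free, a selectivity pattern well established for 2,4,6-trihydroxyaryl ketones.

Step 3
Reactants: 5 (S)-1-[2-hydroxy-4,6-bis(methoxymethoxy)phenyl]-2-methylbutan-1-one; 6 3-chloro-3-methylbut-1-yne
Product: 7 (S)-1-[2,4-bis(methoxymethoxy)-6-(2-methylbut-3-yn-2-yloxy)phenyl]-2-methylbutan-1-one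
Conditions: 6 (1.5 equiv), DBU (1.3 equiv), CuCl2·2H2O (1–5 mol %), MeCN, 0 °C → rt
Reagents that add atoms: none
Why: Copper-catalysed propargylic etherification, in which DBU deprotonates the only free phenol (breaking its hydrogen bond) and the copper acetylide of 6 ionises to a copper-allenylidene-type electrophile that the phenoxide captures at the tertiary carbon, a method known to tolerate hindered and ortho-carbonyl phenols, while 0 °C and a small excess of base protect the ketone α-centre.

Step 4
Reactants: 7 (S)-1-[2,4-bis(methoxymethoxy)-6-(2-methylbut-3-yn-2-yloxy)phenyl]-2-methylbutan-1-one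
Product: 8 (S)-1-[5,7-bis(methoxymethoxy)-2,2-dimethyl-2H-chromen-8-yl]-2-methylbutan-1-one
Conditions: Ph3PAuNTf2 (3 mol %, silver-free), CH2Cl2 (0.05 M), 4 Å MS, 0 °C → rt
Reagents that add atoms: none
Why: The cationic gold(I) centre binds the terminal alkyne and the ring carbon lying between the ether oxygen and the 4-OMOM group adds anti to gold at the terminal alkyne carbon, giving a vinylgold arenium ion that rearomatises and is protodeaurated; the closest known reaction type is the gold- or platinum-catalysed cycloisomerisation (intramolecular hydroarylation) of aryl propargyl ethers, 1,1-dimethyl cases included, to 2H-chromenes. The pyran ring is closed in the 6-endo-dig mode with formation of C4a–C4 only, the O1–C2 bond of the ether being carried over intact. No stereocentre is formed, and the neutral, non-basic catalyst does not touch the ketone α-centre. Regioselectivity is fixed by the substrate because the second carbon ortho to the ether oxygen bears the acyl group, while the attacking carbon is ortho to two oxygens and para to a third and is therefore strongly nucleophilic. Endo rather than 5-exo closure is expected from the unsubstituted alkyne terminus and the short, gem-dimethyl-compressed O–C tether. Ionisation of the tertiary propargylic C–O bond is the process to suppress, which a silver-free, weakly Lewis-acidic phosphine–gold triflimide at 0 °C to room temperature in a non-nucleophilic solvent should achieve.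

Step 5
Reactants: 8 (S)-1-[5,7-bis(methoxymethoxy)-2,2-dimethyl-2H-chromen-8-yl]-2-methylbutan-1-one
Product: 9 (S)-1-(5,7-dihydroxy-2,2-dimethyl-2H-chromen-8-yl)-2-methylbutan-1-one
Conditions: 3 M aq HCl, MeOH, rt → 40 °C (monitored, stopped at full conversion)
Reagents that add atoms: none
Why: Acid-catalysed acetal cleavage (transacetalisation to dimethoxymethane), in which both aryl MOM acetals ionise readily, the ortho one assisted by the neighbouring carbonyl, whereas the 8-acyl group lowers the basicity of the chromene C3=C4 bond so that methanol addition should not compete at or below 40 °C, and dilute acid does not enolise the hindered ketone at a meaningful rate.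

Step 6
Reactants: 10 pentan-3-one; 11 malonyl dichloride
Product: 12 6-ethyl-4-hydroxy-5-methyl-2H-pyran-2-one
Conditions: neat (10 in excess), rt, 2–3 d, HCl vented; trituration and recrystallisation
Reagents that add atoms: none
Why: Tandem C-acylation/O-acylation of a ketone with malonyl dichloride, in which the enol of the symmetrical ketone 10 is acylated at carbon by one acid chloride and the resulting 1,3-dicarbonyl enol closes through oxygen onto the second acid chloride (six-membered lactonisation), giving the 4-hydroxy-2-pyrone with ethyl at C6 and methyl at C5 without regiochemical ambiguity.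

Step 7
Reactants: 12 6-ethyl-4-hydroxy-5-methyl-2H-pyran-2-one; 9 (S)-1-(5,7-dihydroxy-2,2-dimethyl-2H-chromen-8-yl)-2-methylbutan-1-one
Product: 15 target 3-({5,7-dihydroxy-2,2-dimethyl-8-[(2S)-2-methylbutanoyl]-2H-chromen-6-yl}methyl)-6-ethyl-4-hydroxy-5-methyl-2H-pyran-2-one, via Mannich base 13 (not isolated), via methylidene pyrandione 14 (not isolated)
Conditions: 12, Me2N=CH2+ I− (1.0 equiv), MeCN, rt; then 9 (1.0 equiv), 60–70 °C
Reagents that add atoms: N,N-dimethylmethyleneiminium iodide, C=[N+](C)C.[I-]
Why: Mannich reaction followed by elimination and Michael (Friedel–Crafts-type) capture, in which the iminium salt aminomethylates C3 of 12 (its only nucleophilic CH), warming expels dimethylamine to give the 3-methylidene-2,4-dioxopyran, and this quinone-methide-like acceptor is attacked by C6 of 9, the sole unsubstituted aromatic carbon and one flanked by two hydroxyls, which forms the methylene bridge without touching the stereocentre.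

Compound list
1 | (S)-2-methylbutanoic acid | CC[C@H](C)C(=O)O | starting material
2 | phloroglucinol (benzene-1,3,5-triol) | Oc1cc(O)cc(O)c1 | starting material
3 | (S)-2-methylbutanoyl chloride | CC[C@H](C)C(=O)Cl | intermediate
4 | (S)-2-methyl-1-(2,4,6-trihydroxyphenyl)butan-1-one | CC[C@H](C)C(=O)c1c(O)cc(O)cc1O | intermediate
5 | (S)-1-[2-hydroxy-4,6-bis(methoxymethoxy)phenyl]-2-methylbutan-1-one | CC[C@H](C)C(=O)c1c(O)cc(OCOC)cc1OCOC | intermediate
6 | 3-chloro-3-methylbut-1-yne | CC(C)(Cl)C#C | starting material
7 | (S)-1-[2,4-bis(methoxymethoxy)-6-(2-methylbut-3-yn-2-yloxy)phenyl]-2-methylbutan-1-one | CC[C@H](C)C(=O)c1c(OCOC)cc(OCOC)cc1OC(C)(C)C#C | intermediate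
8 | (S)-1-[5,7-bis(methoxymethoxy)-2,2-dimethyl-2H-chromen-8-yl]-2-methylbutan-1-one | CC[C@H](C)C(=O)c1c(OCOC)cc(OCOC)c2C=CC(C)(C)Oc12 | intermediate
9 | (S)-1-(5,7-dihydroxy-2,2-dimethyl-2H-chromen-8-yl)-2-methylbutan-1-one | CC[C@H](C)C(=O)c1c(O)cc(O)c2C=CC(C)(C)Oc12 | intermediate
10 | pentan-3-one | CCC(=O)CC | starting material
11 | malonyl dichloride (propanedioyl dichloride) | O=C(Cl)CC(=O)Cl | starting material
12 | 6-ethyl-4-hydroxy-5-methyl-2H-pyran-2-one | CCc1oc(=O)cc(O)c1C | intermediate
13 | 3-[(dimethylamino)methyl]-6-ethyl-4-hydroxy-5-methyl-2H-pyran-2-one | CCc1oc(=O)c(CN(C)C)c(O)c1C | intermediate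
14 | 6-ethyl-5-methyl-3-methylidene-2H-pyran-2,4(3H)-dione | CCC1=C(C)C(=O)C(=C)C(=O)O1 | intermediate
15 | 3-({5,7-dihydroxy-2,2-dimethyl-8-[(2S)-2-methylbutanoyl]-2H-chromen-6-yl}methyl)-6-ethyl-4-hydroxy-5-methyl-2H-pyran-2-one | CCc1oc(=O)c(Cc2c(O)c3c(c(C(=O)[C@@H](C)CC)c2O)OC(C)(C)C=C3)c(O)c1C | target

Total step count: 7
Longest linear sequence: 6 (steps 1, 2, 3, 4, 5, 7); step 6 is a one-step side branch.

Steps most likely to fail

Step 4. The gold step could fail in three ways: ionisation of the tertiary propargylic C–O bond with loss of the side chain, sequestration of the catalyst as a gold acetylide, or intermolecular arylation at the ring carbon between the two MOM ethers. The fallback sets out from 7 and closes the ring pericyclically instead. Heating 7 in N,N-diethylaniline (or o-xylene) at 150–180 °C should bring about an aromatic propargyl Claisen rearrangement to the only open ortho carbon. After tautomerisation this gives the ortho-allenyl phenol (S)-1-[2-hydroxy-4,6-bis(methoxymethoxy)-3-(3-methylbuta-1,2-dien-1-yl)phenyl]-2-methylbutan-1-one F1, which is not isolated. It should close by 1,5-hydrogen shift and oxa-6π electrocyclisation to 8, where the route resumes. The MOM ethers and the α-centre should tolerate these neutral thermal conditions.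

Step 3. The hydrogen-bonded, ortho-acylated phenoxide may alkylate sluggishly, so that elimination of 6 to the enyne or base-induced epimerisation of the ketone α-centre takes over. The fallback sets out from 5 and builds the alkyne by homologation instead of delivering it by substitution. O-Alkylation of 5 with 2-bromo-2-methylpropanal (K2CO3, DMF, rt → 50 °C), an activated α-halo carbonyl electrophile, should give the aldehyde (S)-2-[3,5-bis(methoxymethoxy)-2-(2-methylbutanoyl)phenoxy]-2-methylpropanal F2. Seyferth–Gilbert homologation of F2 with dimethyl (1-diazo-2-oxopropyl)phosphonate (K2CO3, MeOH, 0 °C → rt) should then convert the aldehyde into the terminal alkyne 7, where the route resumes. The hindered aryl ketone should not react with the diazophosphonate; the ee should be checked afterwards.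

Step 7. The methylidene pyrandione may be consumed by dimerisation, by capture with pyrone set free through retro-Mannich exchange (symmetrical methylene-bis-pyrone), or by O-alkylation of the phenol. The fallback sets out from 9 and reverses the roles of the partners. Aminomethylation of 9 at C6 with N,N-dimethylmethyleneiminium iodide (MeCN, rt) should give the phenolic Mannich base (S)-1-{6-[(dimethylamino)methyl]-5,7-dihydroxy-2,2-dimethyl-2H-chromen-8-yl}-2-methylbutan-1-one F3. Heating F3 with 12 in 1,4-dioxane at 80–100 °C should expel dimethylamine and generate the ortho-quinone methide (S)-7-hydroxy-2,2-dimethyl-6-methylidene-8-(2-methylbutanoyl)-2H-chromen-5(6H)-one F4, which is not isolated. Capture of F4 at C3 of the pyrone should give 15 directly.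

Further compounds
F1 | step 4 | (S)-1-[2-hydroxy-4,6-bis(methoxymethoxy)-3-(3-methylbuta-1,2-dien-1-yl)phenyl]-2-methylbutan-1-one | CC[C@H](C)C(=O)c1c(O)c(C=C=C(C)C)c(OCOC)cc1OCOC
F2 | step 3 | (S)-2-[3,5-bis(methoxymethoxy)-2-(2-methylbutanoyl)phenoxy]-2-methylpropanal | CC[C@H](C)C(=O)c1c(OCOC)cc(OCOC)cc1OC(C)(C)C=O
F3 | step 7 | (S)-1-{6-[(dimethylamino)methyl]-5,7-dihydroxy-2,2-dimethyl-2H-chromen-8-yl}-2-methylbutan-1-one | CC[C@H](C)C(=O)c1c(O)c(CN(C)C)c(O)c2C=CC(C)(C)Oc12
F4 | step 7 | (S)-7-hydroxy-2,2-dimethyl-6-methylidene-8-(2-methylbutanoyl)-2H-chromen-5(6H)-one | CC[C@H](C)C(=O)C1=C(O)C(=C)C(=O)C2=C1OC(C)(C)C=C2
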